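## Retrosynthetic overview

1. Target 20 comes from 19 by a last-step CAN unmasking of the A-half quinone.
2. Key step: ring B and the axis are made together. The O5–C5′ lactone-tethered cyclic vinylketene acetal 12 reacts with enantiopure sulfinylquinone 18 by [4+2], sulfoxide elimination and aryloxide-expelling aromatisation. No aryl–aryl coupling is used.
3. 12 comes from a seven-membered enol-lactone, closed by RCM of the 5-O-acrylate/6-methallyl juglone 9.
4. Ring A comes from a Brassard-type [4+2] of vinylketene acetal 4 with 2,5-dibromobenzoquinone, followed by Br→OEt exchange.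
5. The future C6–C8′ biaryl bond is made first, as an sp3–sp3 bond, by α-methallylation of ethyl senecioate. Ring order: A-quinone ring (purchased), ring A, oxepinone tether, then ring B built onto the B-quinone ring.

**Assumption:** the SMILES carries no stereodescriptor, and the only stereoelement is the tetra-ortho-substituted C6–C8′ axis. I target one atropisomer, (P) = (aS). Viewed along C6→C8′, going from C5(OH) to C8a′ is a 90° clockwise turn. The two enantiomers of 16 give opposite atropisomers by the same route.

**Locants:** juglone numbering throughout. Plain numbers are the A half (6-linked, 2-OEt). Primed numbers are the B half (8′-linked, 3′-OEt).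

## Route

**Step 1**
- Reactants: 1 ethyl 3-methylbut-2-enoate; 2 3-bromo-2-methylprop-1-ene
- Product: 3 ethyl 4-methyl-2-(prop-1-en-2-yl)pent-4-enoate (racemic; this centre becomes C6 and is flattened in step 2)
- Conditions: LDA, THF–DMPU, −78 °C; then 2, −78 → 0 °C
- Reagents that add atoms: methallyl bromide (2), C=C(C)CBr
- Why: Deconjugative α-alkylation of the lithium dienolate (α-attack is the kinetic rule with allylic halides) makes the future biaryl bond as a simple sp3–sp3 bond.

**Step 2**
- Reactants: 3
- Product: 4 [1-ethoxy-3-methyl-2-(2-methylallyl)buta-1,3-dien-1-yl]oxy-trimethylsilane (acetal E/Z mixture, irrelevant)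
- Conditions: LDA, THF, −78 °C; TMSCl
- Reagents that add atoms: TMSCl, C[Si](C)(C)Cl
- Why: Deprotonation of the doubly activated (α-ester, allylic) C–H and O-silylation of the hindered dienolate give a mixed vinylketene acetal (Brassard-type diene).

**Step 3**
- Reactants: 4; 5 2,5-dibromo-1,4-benzoquinone
- Product: 6 2-bromo-5-hydroxy-7-methyl-6-(2-methylallyl)-1,4-naphthoquinone
- Conditions: 5 (1.2 equiv), NaHCO3 (s), PhMe, −40 °C → rt; then SiO2, CH2Cl2
- Reagents that add atoms: 5, O=C1C=C(Br)C(=O)C=C1Br
- Why: In this Brassard vinylketene-acetal/haloquinone [4+2] annulation the CH2 terminus bonds to the Br-free carbon and the acetal carbon to C–Br, loss of HBr and EtOH/TMS then aromatises to the peri-hydroxyquinone with Br left at C2, and NaHCO3 prevents HBr-induced cyclisation of the phenol onto the methallyl group.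

**Step 4**
- Reactants: 6
- Product: 7 2-ethoxy-5-hydroxy-7-methyl-6-(2-methylallyl)-1,4-naphthoquinone
- Conditions: NaOEt (2.1 equiv), EtOH, 0 °C
- Reagents that add atoms: ethanol/ethoxide, CCO
- Why: Ipso addition–elimination (vinylogous acyl substitution) at C2–Br places the ethoxy group exactly where the bromine was.

**Step 5**
- Reactants: 7; 8 acryloyl chloride
- Product: 9 2-ethoxy-7-methyl-6-(2-methylallyl)-1,4-dioxo-1,4-dihydronaphthalen-5-yl acrylate
- Conditions: 8, i-Pr2NEt, DMAP (cat.), CH2Cl2, 0 °C
- Reagents that add atoms: acryloyl chloride (8), C=CC(=O)Cl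
- Why: DMAP-catalysed O-acylation of the only hydroxyl brings in C5′ and C6′.

**Step 6**
- Reactants: 9
- Product: 10 lactone-quinone: 2-ethoxy-7-methyl-1,4-naphthoquinone with O5 and C6 bridged by –C(=O)–CH=C(CH3)–CH2– (a naphtho[1,2-b]oxepin-2(5H)-one; ring alkene necessarily Z)
- Conditions: Hoveyda–Grubbs II (5–10 mol %), PhMe (2 mM), 80 °C
- Reagents that add atoms: none
- Why: Ring-closing metathesis of the acrylate with the 1,1-disubstituted olefin gives the seven-membered trisubstituted enoate, and the quinone suppresses Ru–H olefin isomerisation.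

**Step 7**
- Reactants: 10
- Product: 11 the same lactone on a 2-ethoxy-1,4-dimethoxy-7-methylnaphthalene core
- Conditions: Na2S2O4, EtOAc/H2O, rt; then Me2SO4, K2CO3, acetone, reflux, N2
- Reagents that add atoms: dimethyl sulfate, COS(=O)(=O)OC
- Why: Reductive methylation masks the quinone against strong base; O5 is already protected as the lactone, and anhydrous carbonate does not open it.

**Step 8**
- Reactants: 11
- Product: 12 2-(trimethylsilyloxy)naphtho[1,2-b]oxepine, ring sequence O5–C5′(OTMS)=C6′H–C7′(CH3)=C8′H–C6 (used crude)
- Conditions: LDA, TMSCl (in situ), THF, −78 °C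
- Reagents that add atoms: TMSCl, C[Si](C)(C)Cl
- Why: Vinylogous (γ) deprotonation with O-silylation takes the ring CH2, which is benzylic and cis to the carbonyl and so is kinetically preferred over the trans CH3, and the −78 °C in-situ trap avoids ketene/aryloxide fragmentation.

**Step 9**
- Reactants: 13 3-bromo-5-ethoxy-4-hydroxybenzaldehyde (catalogue compound; also available by Br2/AcOH on ethyl vanillin)
- Product: 14 2-bromo-6-ethoxybenzene-1,4-diol
- Conditions: 30 % H2O2, aq NaOH, rt, N2; then HCl
- Reagents that add atoms: hydrogen peroxide, OO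
- Why: Dakin oxidation of a p-hydroxybenzaldehyde proceeds by aryl migration and formate hydrolysis.

**Step 10**
- Reactants: 14
- Product: 15 1-bromo-3-ethoxy-2,5-dimethoxybenzene
- Conditions: MeI, K2CO3, acetone, reflux
- Reagents that add atoms: methyl iodide, CI
- Why: Williamson O-methylation of both phenols.

**Step 11**
- Reactants: 15; 16 menthyl p-toluenesulfinate (crystalline diastereomer, whichever enantiomer leads to the target atropisomer)
- Product: 17 1-ethoxy-2,5-dimethoxy-3-(p-tolylsulfinyl)benzene
- Conditions: n-BuLi, THF, −78 °C; cannulate into 16, THF, −78 °C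
- Reagents that add atoms: 16, CC1CCC(C(C1)OS(=O)c2ccc(C)cc2)C(C)C
- Why: Li–Br exchange followed by Andersen sulfoxide synthesis sets the sulfur stereocentre by clean SN2 inversion at sulfur.

**Step 12**
- Reactants: 17
- Product: 18 2-ethoxy-6-(p-tolylsulfinyl)-1,4-benzoquinone
- Conditions: CAN, MeCN/H2O, rt
- Reagents that add atoms: water (source of the quinone oxygens), O
- Why: CAN oxidative demethylation of the para-dimethoxy pair leaves the sulfoxide and the ethoxy group untouched.

**Step 13 (key step)**
- Reactants: 12; 18
- Product: 19 (P)-3′-ethoxy-5′-hydroxy-7′-methyl-8′-(6-ethoxy-1-hydroxy-5,8-dimethoxy-3-methylnaphthalen-2-yl)-1′,4′-naphthoquinone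
- Conditions: 18 (1.1 equiv, enantiomer chosen for the axis of 19), 4 Å MS, CH2Cl2, −78 °C → rt; then Et3N·3HF, THF, 0 °C
- Reagents that add atoms: 18, Cc1ccc(cc1)S(=O)C1=CC(=O)C=C(OCC)C1=O
- Why: Proposed new method: the s-cis-locked cyclic vinylketene acetal should add across C2=C3 of 18 like a Brassard diene (nucleophilic C8′ to C3, which is β to both the sulfinyl group and the more electrophilic C1=O; acetal carbon C5′ to C2), endo and on the sulfur lone-pair face of the s-cis sulfoxide rotamer, to give a 2-oxabicyclo[3.2.2]nonadiene; syn-elimination of p-TolSOH restores the quinone, and ionisation of the bridging C5′–OAr bond followed by loss of H-8′ aromatises ring B, so the bridgehead configuration becomes the axis with O5 held on the ring-B face it departs from, giving (P) with the appropriate enantiomer of 18; the closest known reaction types are the vinylketene-acetal/haloquinone annulation, the tandem Diels–Alder/sulfoxide elimination of enantiopure sulfinylquinones, [4+2] additions across C2–C5 of tropones and azepines, and central-to-axial chirality conversion on aromatisation.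

**Step 14**
- Reactants: 19
- Product: 20 (P)-3,2′-diethoxyisodiospyrin (target)
- Conditions: CAN (2.5 equiv), MeCN/H2O, 0 °C
- Reagents that add atoms: water, O
- Why: CAN oxidative demethylation attacks the most electron-rich (p-dimethoxy) ring to give the 2-ethoxy-1,4-quinone, while the B quinone, the chelated OH groups and both OEt groups are inert and the tetra-ortho-substituted axis cannot rotate at 0 °C.

**Stereochemical note:** the enantiomer of 18 decides the sense of the axis, on the model of lone-pair-face attack on the s-cis rotamer with an endo approach. Endo and exo attack on the same quinone face give opposite axes. The sense and the er must therefore be checked by ECD or X-ray on 19.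

## Compound list

| No. | Name | SMILES | Role |
|---|---|---|---|
| 1 | ethyl 3-methylbut-2-enoate | CCOC(=O)C=C(C)C | starting material |
| 2 | 3-bromo-2-methylprop-1-ene | C=C(C)CBr | starting material |
| 3 | ethyl 4-methyl-2-(prop-1-en-2-yl)pent-4-enoate (rac) | CCOC(=O)C(CC(C)=C)C(C)=C | intermediate |
| 4 | vinylketene ethyl TMS acetal | CCOC(O[Si](C)(C)C)=C(CC(C)=C)C(C)=C | intermediate |
| 5 | 2,5-dibromo-1,4-benzoquinone | O=C1C=C(Br)C(=O)C=C1Br | starting material |
| 6 | 2-bromo-5-hydroxy-7-methyl-6-methallyl-1,4-naphthoquinone | O=C1C(Br)=CC(=O)c2c1cc(C)c(CC(C)=C)c2O | intermediate |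
| 7 | 2-ethoxy-5-hydroxy-7-methyl-6-methallyl-1,4-naphthoquinone | CCOC1=CC(=O)c2c(O)c(CC(C)=C)c(C)cc2C1=O | intermediate |
| 8 | acryloyl chloride | C=CC(=O)Cl | starting material |
| 9 | 5-O-acrylate of 7 | CCOC1=CC(=O)c2c(OC(=O)C=C)c(CC(C)=C)c(C)cc2C1=O | intermediate |
| 10 | oxepinone-fused quinone | CCOC1=CC(=O)c2c3OC(=O)C=C(C)Cc3c(C)cc2C1=O | intermediate |
| 11 | oxepinone-fused 2-ethoxy-1,4-dimethoxynaphthalene | CCOc1cc(OC)c2c3OC(=O)C=C(C)Cc3c(C)cc2c1OC | intermediate |
| 12 | 2-TMSO-naphthoxepine (cyclic vinylketene acetal) | CCOc1cc(OC)c2c3OC(O[Si](C)(C)C)=CC(C)=Cc3c(C)cc2c1OC | intermediate |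
| 13 | 3-bromo-5-ethoxy-4-hydroxybenzaldehyde | CCOc1cc(C=O)cc(Br)c1O | starting material |
| 14 | 2-bromo-6-ethoxybenzene-1,4-diol | CCOc1cc(O)cc(Br)c1O | intermediate |
| 15 | 1-bromo-3-ethoxy-2,5-dimethoxybenzene | CCOc1cc(OC)cc(Br)c1OC | intermediate |
| 16 | menthyl p-toluenesulfinate (one enantiomer of the crystalline diastereomer; 16–18 are drawn without their configuration) | CC1CCC(C(C1)OS(=O)c2ccc(C)cc2)C(C)C | starting material |
| 17 | 1-ethoxy-2,5-dimethoxy-3-(p-tolylsulfinyl)benzene | Cc1ccc(cc1)S(=O)c1cc(OC)cc(OCC)c1OC | intermediate |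
| 18 | 2-ethoxy-6-(p-tolylsulfinyl)-1,4-benzoquinone | Cc1ccc(cc1)S(=O)C1=CC(=O)C=C(OCC)C1=O | intermediate |
| 19 | (P)-biaryl, A half still the dimethyl ether (axis not expressible in SMILES) | CCOc1cc(OC)c2c(O)c(-c3c(C)cc(O)c4c3C(=O)C=C(OCC)C4=O)c(C)cc2c1OC | intermediate |
| 20 | (P)-3,2′-diethoxyisodiospyrin (axis not expressible in SMILES) | CCOC1=CC(=O)c2c(cc(C)c(-c3c(C)cc(O)c4c3C(=O)C=C(OCC)C4=O)c2O)C1=O | target |

## Step count

- Total steps: 14.
- Longest linear sequence: 10 (steps 1–8, 13, 14).

## Steps most likely to fail

1. **Step 13.**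
   - Risk: the twisted oxepine diene may be sluggish, the reaction may stop at the vinylogous Michael adduct, or endo/exo leakage may erode the er.
   - Fallback: cut the tether. Open 11 with NaOEt/EtOH to the (Z)-enoate naphthol, protect O5 as MOM, and convert with LDA/TMSCl into the open-chain 4-aryl vinylketene acetal.
   - Then run a conventional Brassard annulation with whichever enantiomer of 18 gives the target axis here, relying on untethered point-to-axial transfer.
   - If selectivity is still poor, annulate with achiral 2-bromo-6-ethoxybenzoquinone and resolve rac-19 as diastereomeric O-camphanates.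
2. **Step 6.**
   - Risk: this RCM must form a hindered, trisubstituted, acrylate-derived seven-membered ring.
   - Fallback: carry the C4 unit from the start. Alkylate 1 with tert-butyl (Z)-4-bromo-3-methylbut-2-enoate instead of 2, run steps 2–4 as written, and close the same lactone by TFA then TFAA (mixed-anhydride O-acylation of 5-OH).
3. **Step 14.**
   - Risk: CAN acts on a substrate with a free, electron-rich naphthol, so over-oxidation is possible.
   - Fallback: change the mask in step 7 to a bis-MOM hydroquinone (Na2S2O4; MOMCl, i-Pr2NEt). The endgame then becomes non-oxidative HCl/EtOH cleavage, where ethoxy exchange is degenerate, followed by mild air or Ag2O oxidation.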